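(The numbers in the tables come from a simulation from invented constants; scatter was added.)

A flask cannot lose more starting material than was charged, so at a fixed time and charge the percentage lost cannot rise in step with the catalyst indefinitely. Two earlier runs differ in their catalyst charge, and the new flask has a charge between theirs.

common to all: starting material 0.18 M; gas 30 mM (held)
- Saturday's: free catalyst 12 mM; run made earlier
- Monday's: free catalyst 27 mM; run made earlier
- flask: free catalyst 18 mM; time 40 h

- Saturday's (time / h: target / %, catalyst intermediate D / %, starting material / %): 6.00: 4, 3, 95; 12.0: 6, 3, 89; 20.0: 15, 1, 79; 25.0: 21, 3, 74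
- Monday's (time / h: target / %, catalyst intermediate D / %, starting material / %): 2.00: 0, 0, 97; 4.00: 2, 2, 93; 10.0: 12, 3, 82; 25.0: 35, 3, 52

(scatter of a reading: 1.5 percentage points)

- concentration of target at 40 h, in M
- concentration of catalyst intermediate D at 40 h, in M

- what was read earlier has a scatter of 1.5 percentage points, one standard deviation
- at the start none of the gas is in solution

Monday's run holds 2.25 times Saturday's catalyst, yet at 25.0 h it has lost just 1.85 times as much starting material. The fraction left narrows this gap when its logarithm is taken as a bare yardstick read at that one time, with no claim of an order in starting material.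

| Run | Free catalyst | Left | ln(charged/left) | Decay per catalyst-hour |
|---|---|---|---|---|
| Saturday's | 12 mM | 74% | 0.301 | 1.00 L mol⁻¹ h⁻¹ |
| Monday's | 27 mM | 52% | 0.654 | 0.969 L mol⁻¹ h⁻¹ |

The logarithms stand at a ratio of 2.17, close to the catalyst ratio. The decay per catalyst-hour, the logarithm of charged over left divided by catalyst charge and time, reads 0.986 L mol⁻¹ h⁻¹ on average.

As an estimate for the flask, this yardstick leaves 49.2% of the starting material at 40 h, so about 0.0915 M has reacted. This reckoning puts [target] between 0.0735 M and 0.0915 M, the lower end taking the whole catalyst charge as still loaded. [Catalyst intermediate D] reads 3% at 25.0 h in Saturday's run and 3% in Monday's, which gives about 0.00540 M here.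

The forecast, on a “rate about first order in catalyst”, gives 0.083 M of target and 0.0047 M of catalyst intermediate D, the latter lower than this reading.

The flask gives 0.0868 M of target and 0.00409 M of catalyst intermediate D, with 45% of the starting material left.

    reagent + free catalyst → catalyst intermediate A (k = 0.00780 L mol⁻¹ s⁻¹)
    catalyst intermediate A ⇌ catalyst intermediate B (K = 4.00, k = 6.80 × 10⁻⁴ s⁻¹)
    starting material + catalyst intermediate B → catalyst intermediate C (k = 0.0300 L mol⁻¹ s⁻¹)
    catalyst intermediate C ⇌ by-product + catalyst intermediate D (K = 0.310 M, k = 1.70 × 10⁻⁴ s⁻¹)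
    catalyst intermediate D → catalyst intermediate E (k = 1.60 × 10⁻⁴ s⁻¹)
    catalyst intermediate E ⇌ free catalyst + target (K = 0.210 M, k = 8.90 × 10⁻⁴ s⁻¹)
    gas ⇌ reagent, rate k7*(csat - [reagent]) (kL = 5.30 × 10⁻⁵ s⁻¹)

That remainder gives the flask a decay per catalyst-hour of 1.10 L mol⁻¹ h⁻¹, against 0.986 L mol⁻¹ h⁻¹ from the runs. The neighbouring flask is the same charge read at 25 h. There 0.986 L mol⁻¹ h⁻¹ leaves 64.2%, so 0.0645 M has reacted, and [target] falls between 0.0465 M and 0.0645 M. The neighbouring flask shows 65% of the starting material left and [target] at 0.0510 M.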